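**Retrosynthetic overview**

- The last skeletal bond is C3–C5' between the two dihydrobenzofurans. It is cut to a C3 redox-active ester on the styryl-bearing ring and a C5' arylzinc of the 7'-oxygenated ring. Before that, the C4 styryl group is cut by a Heck disconnection to a C4 triflate.
- The strategy rests on one feature: O1, C2 with its 4-hydroxyphenyl group, C3 and the benzo ring C3a–C7a (styryl at C4, OH at C6) are a (2S)-5,7-dioxygenated flavanone whose carbonyl carbon C4 has been pushed out of the ring onto C3. The unprimed furan ring is therefore made by an oxidative 1,2-aryl shift (ring contraction) that forms C3–C3a and leaves CO2Me on C3 as the handle for the aryl group.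
- The flavanone comes from phloroacetophenone by differential O-protection, chromone formation, enantioselective conjugate addition of the arylboronic acid (sets C2) and mesylation.
- The primed ring (O1', C2', C3', C3a'–C7a') is closed separately from 5-bromo-o-vanillin by dirhodium-carbene C–H insertion (C2'–C3' bond), epimerised to trans and reprotected as silyl ethers.
- Ring order: pyranone ring, contracted to the unprimed furan ring; primed furan ring in parallel. No ring is formed after fragment union, and the final deprotections avoid acid, which could cyclise the stilbene onto a neighbouring arene.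

Key step: step 6

Assumption: (R)-t-BuPyOx (step 4) and Rh2(R-PTAD)4 (step 17) are taken to be the catalyst antipodes that give the (2S)-flavanone and the (3R)-configured insertion product; if either sense of induction proves opposite, the mirror-image catalyst is used with no other change.

**Route**

Step 1
Reactants: 1 2',4',6'-trihydroxyacetophenone
Product: 2 2',6'-dihydroxy-4'-(triisopropylsilyloxy)acetophenone
Conditions: TIPSCl (1.05 equiv), imidazole, DMF, 0 °C
Reagents that add atoms: triisopropylsilyl chloride, CC(C)[Si](Cl)(C(C)C)C(C)C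
Why: Chemoselective O-silylation should occur at the 4'-hydroxyl because it is the only one not hydrogen-bonded to the acetyl group.

Step 2
Reactants: 2 2',6'-dihydroxy-4'-(triisopropylsilyloxy)acetophenone
Product: 3 2'-benzyloxy-6'-hydroxy-4'-(triisopropylsilyloxy)acetophenone
Conditions: BnOH, PPh3, DIAD, THF, 0 °C to rt
Reagents that add atoms: benzyl alcohol, OCc1ccccc1
Why: Mitsunobu etherification benzylates one of the two equivalent ortho phenols under neutral conditions that spare the silyl ether, and it should stop there because the remaining hydroxyl is chelated to the ketone.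

Step 3
Reactants: 3 2'-benzyloxy-6'-hydroxy-4'-(triisopropylsilyloxy)acetophenone
Product: 5 5-benzyloxy-7-(triisopropylsilyloxy)chromen-4-one, via enaminone 4 (not isolated)
Conditions: Me2NCH(OMe)2, toluene, 90 °C; then aq HCl, CH2Cl2, rt
Reagents that add atoms: N,N-dimethylformamide dimethyl acetal, COC(OC)N(C)C
Why: Enaminone formation at the acetyl methyl group, followed by acid-promoted addition of the phenol and loss of dimethylamine, is the standard chromone synthesis from 2'-hydroxyacetophenones.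

Step 4
Reactants: 5 5-benzyloxy-7-(triisopropylsilyloxy)chromen-4-one; 6 4-hydroxyphenylboronic acid
Product: 7 (2S)-5-O-benzyl-7-O-(triisopropylsilyl)naringenin
Conditions: Pd(OCOCF3)2 (5 mol%), (R)-t-BuPyOx (6 mol%), NH4PF6, H2O, ClCH2CH2Cl, 60 °C
Reagents that add atoms: none
Why: Enantioselective conjugate addition of an arylboronic acid to a chromone, catalysed by a pyridine-oxazoline complex of divalent palladium, in which the tert-butyl group of the ligand directs aryl transfer to one face of C2 and sets the (2S) centre without base that could open the flavanone.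

Step 5
Reactants: 7 (2S)-5-O-benzyl-7-O-(triisopropylsilyl)naringenin
Product: 8 (2S)-5-O-benzyl-4'-O-methanesulfonyl-7-O-(triisopropylsilyl)naringenin
Conditions: MsCl, Et3N, CH2Cl2, −20 to 0 °C
Reagents that add atoms: methanesulfonyl chloride, CS(=O)(=O)Cl
Why: Fast O-sulfonylation of the phenol at low temperature should outrun base-induced ring opening at C2 and installs the electron-withdrawing group that deactivates the C2 aryl ring for the next step.

Step 6
Reactants: 8 (2S)-5-O-benzyl-4'-O-methanesulfonyl-7-O-(triisopropylsilyl)naringenin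
Product: 11 methyl (2S,3S)-4-benzyloxy-2-[4-(methanesulfonyloxy)phenyl]-6-(triisopropylsilyloxy)-2,3-dihydrobenzofuran-3-carboxylate (2,3-trans), via methyl enol ether 9 (not isolated), via C3-phenyliodonio dimethyl ketal 10 (not isolated)
Conditions: PhI(OAc)2 (1.2 equiv), H2SO4 (cat.), HC(OMe)3/MeOH, 0 °C to rt
Reagents that add atoms: methanol, CO; trimethyl orthoformate, COC(OC)OC (either supplies the ester methoxy group)
Why: Acid and orthoformate convert the ketone into its methyl enol ether 9, which PhI(OAc)2 attacks at C3 on the face anti to the pseudo-equatorial C2 aryl group while methanol caps C4, giving the C3-phenyliodonio dimethyl ketal 10. The arene carbon C4a (flavanone numbering), which carries oxygen at both ortho positions and at the para position, then shifts from C4 to C3 through a phenonium-type bridge antiperiplanar to the departing iodobenzene, and the dimethoxycarbenium ion left at the old C4 collapses to the methyl ester. The closest known reaction is the oxidative ring contraction of flavanones to trans methyl 2-aryl-2,3-dihydrobenzofuran-3-carboxylates by trivalent iodine or trivalent thallium in trimethyl orthoformate. The five-membered ring (O1, C2, C3, C3a, C7a) is closed by the 1,2-aryl shift itself, a contraction of the chromanone in which the C3–C3a bond forms as the C4–C4a bond breaks. C2 is carried over unchanged from 8 and controls the new C3 centre, because anti iodination followed by inversion at C3 places the ester trans to the C2 aryl group and gives (2S,3S). The step needs the benzo ring to migrate in preference to the C2 aryl group (isoflavone) and to elimination (flavone), which is secured by the trioxygenated migrating ring and by the mesylate, which deactivates the C2 aryl ring and also disfavours acid ionisation of the C2–O bond.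

Step 7
Reactants: 11 methyl (2S,3S)-4-benzyloxy-2-[4-(methanesulfonyloxy)phenyl]-6-(triisopropylsilyloxy)-2,3-dihydrobenzofuran-3-carboxylate
Product: 12 methyl (2S,3S)-4-hydroxy-2-[4-(methanesulfonyloxy)phenyl]-6-(triisopropylsilyloxy)-2,3-dihydrobenzofuran-3-carboxylate
Conditions: H2 (1 atm), Pd/C, EtOAc, rt
Reagents that add atoms: none
Why: Hydrogenolysis of the primary benzyl aryl ether should be much faster than cleavage of the hindered cyclic C2–O bond, whose benzylic carbon is deactivated by the mesyloxyphenyl group, and the mesylate, silyl ether and ester are inert.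

Step 8
Reactants: 12 methyl (2S,3S)-4-hydroxy-2-[4-(methanesulfonyloxy)phenyl]-6-(triisopropylsilyloxy)-2,3-dihydrobenzofuran-3-carboxylate
Product: 13 methyl (2S,3S)-2-[4-(methanesulfonyloxy)phenyl]-4-(trifluoromethanesulfonyloxy)-6-(triisopropylsilyloxy)-2,3-dihydrobenzofuran-3-carboxylate
Conditions: Tf2O, pyridine, CH2Cl2, 0 °C
Reagents that add atoms: trifluoromethanesulfonic anhydride, O=S(=O)(OS(=O)(=O)C(F)(F)F)C(F)(F)F
Why: O-Triflation of the only free phenol turns C4 into a cross-coupling electrophile that the much less reactive aryl mesylate cannot compete with.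

Step 9
Reactants: 14 4-acetoxystyrene
Product: 16 4-(triisopropylsilyloxy)styrene, via 4-vinylphenol 15 (not isolated)
Conditions: K2CO3 (cat.), MeOH, 0 °C; evaporate; TIPSCl, imidazole, DMF, rt
Reagents that add atoms: triisopropylsilyl chloride, CC(C)[Si](Cl)(C(C)C)C(C)C
Why: Transesterification of the aryl acetate and immediate silylation give a styrene whose phenol protection survives the later ester cleavage, without isolating the polymerisation-prone 4-vinylphenol.

Step 10
Reactants: 13 methyl (2S,3S)-2-[4-(methanesulfonyloxy)phenyl]-4-(trifluoromethanesulfonyloxy)-6-(triisopropylsilyloxy)-2,3-dihydrobenzofuran-3-carboxylate; 16 4-(triisopropylsilyloxy)styrene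
Product: 17 methyl (2S,3S)-2-[4-(methanesulfonyloxy)phenyl]-6-(triisopropylsilyloxy)-4-[(E)-4-(triisopropylsilyloxy)styryl]-2,3-dihydrobenzofuran-3-carboxylate
Conditions: Pd(OAc)2, P(o-tol)3, LiCl, Et3N, DMF, 90 °C
Reagents that add atoms: none
Why: Heck reaction in which zerovalent palladium inserts into the aryl triflate, the chloride additive and monodentate phosphine keep the neutral pathway so that the aryl group adds to the terminal alkene carbon, and syn β-hydride elimination gives the E stilbene.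

Step 11
Reactants: 17 methyl (2S,3S)-2-[4-(methanesulfonyloxy)phenyl]-6-(triisopropylsilyloxy)-4-[(E)-4-(triisopropylsilyloxy)styryl]-2,3-dihydrobenzofuran-3-carboxylate
Product: 18 (2S,3S)-2-[4-(methanesulfonyloxy)phenyl]-6-(triisopropylsilyloxy)-4-[(E)-4-(triisopropylsilyloxy)styryl]-2,3-dihydrobenzofuran-3-carboxylic acid
Conditions: Me3SnOH, ClCH2CH2Cl, 80 °C; 5% HCl work-up
Reagents that add atoms: trimethyltin hydroxide, C[Sn](C)(C)O
Why: Tin hydroxide-mediated methyl ester cleavage is near neutral, so it should avoid the C3 enolate that could expel the ring phenoxide by β-elimination, and it spares the mesylate and the aryl silyl ethers.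

Step 12
Reactants: 18 (2S,3S)-2-[4-(methanesulfonyloxy)phenyl]-6-(triisopropylsilyloxy)-4-[(E)-4-(triisopropylsilyloxy)styryl]-2,3-dihydrobenzofuran-3-carboxylic acid
Product: 19 1,3-dioxoisoindolin-2-yl (2S,3S)-2-[4-(methanesulfonyloxy)phenyl]-6-(triisopropylsilyloxy)-4-[(E)-4-(triisopropylsilyloxy)styryl]-2,3-dihydrobenzofuran-3-carboxylate
Conditions: N-hydroxyphthalimide, DIC, DMAP (cat.), CH2Cl2, rt
Reagents that add atoms: N-hydroxyphthalimide, ON1C(=O)c2ccccc2C1=O
Why: Carbodiimide (Steglich-type) esterification gives the redox-active N-acyloxyphthalimide needed for decarboxylative coupling.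

Step 13
Reactants: 20 5-bromo-2-hydroxy-3-methoxybenzaldehyde; 21 4-methoxybenzyl chloride
Product: 22 5-bromo-3-methoxy-2-(4-methoxybenzyloxy)benzaldehyde
Conditions: K2CO3, KI (cat.), DMF, 50 °C
Reagents that add atoms: none
Why: Williamson etherification of the phenol installs the benzylic CH2 that will become C2' with its 4-oxygenated aryl group.

Step 14
Reactants: 22 5-bromo-3-methoxy-2-(4-methoxybenzyloxy)benzaldehyde; 23 1-bromo-3,5-dimethoxybenzene
Product: 25 [5-bromo-3-methoxy-2-(4-methoxybenzyloxy)phenyl](3,5-dimethoxyphenyl)methanol (racemic), via arylmagnesium bromide 24 (not isolated)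
Conditions: 23, Mg, THF; then 22, THF, 0 °C; NH4Cl (aq)
Reagents that add atoms: none
Why: Grignard addition to the aldehyde is fast at 0 °C, where the aryl bromide of 22 does not undergo halogen-magnesium exchange.

Step 15
Reactants: 25 [5-bromo-3-methoxy-2-(4-methoxybenzyloxy)phenyl](3,5-dimethoxyphenyl)methanol
Product: 26 [5-bromo-3-methoxy-2-(4-methoxybenzyloxy)phenyl](3,5-dimethoxyphenyl)methanone
Conditions: Dess–Martin periodinane, NaHCO3, CH2Cl2, rt
Reagents that add atoms: none
Why: Dess–Martin oxidation of the diarylmethanol gives the diaryl ketone without touching the ethers or the bromide.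

Step 16
Reactants: 26 [5-bromo-3-methoxy-2-(4-methoxybenzyloxy)phenyl](3,5-dimethoxyphenyl)methanone
Product: 27 hydrazone of ketone 26 (E/Z mixture)
Conditions: N2H4·H2O, AcOH (cat.), EtOH, 80 °C
Reagents that add atoms: hydrazine, NN
Why: Acid-catalysed condensation of hydrazine with the diaryl ketone gives the hydrazone that serves as the diazo precursor.

Step 17
Reactants: 27 hydrazone of ketone 26
Product: 29 (2S,3R)-5-bromo-3-(3,5-dimethoxyphenyl)-7-methoxy-2-(4-methoxyphenyl)-2,3-dihydrobenzofuran (2,3-cis), via diaryldiazomethane 28 (not isolated)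
Conditions: MnO2, CH2Cl2, 0 °C; filter; Rh2(R-PTAD)4 (1 mol%), CH2Cl2, 0 °C to rt
Reagents that add atoms: none
Why: MnO2 dehydrogenates the hydrazone to the diaryldiazomethane, and the derived donor/donor dirhodium carbene inserts intramolecularly into the activated benzylic C–H bond of the 4-methoxybenzyl ether to close the five-membered ring, the chiral carboxylate ligands setting C3' as (R) and the concerted insertion giving the 2,3-cis product.

Step 18
Reactants: 29 (2S,3R)-5-bromo-3-(3,5-dimethoxyphenyl)-7-methoxy-2-(4-methoxyphenyl)-2,3-dihydrobenzofuran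
Product: 30 (2R,3R)-5-bromo-3-(3,5-dimethoxyphenyl)-7-methoxy-2-(4-methoxyphenyl)-2,3-dihydrobenzofuran (2,3-trans)
Conditions: CF3CO2H, CH2Cl2, 0 °C to rt
Reagents that add atoms: none
Why: Acid-mediated epimerisation by reversible ionisation of the C2'–O bond to the 4-methoxybenzylic cation and reclosure should converge on the thermodynamically favoured trans isomer, inverting C2' only and leaving C3' untouched.

Step 19
Reactants: 30 (2R,3R)-5-bromo-3-(3,5-dimethoxyphenyl)-7-methoxy-2-(4-methoxyphenyl)-2,3-dihydrobenzofuran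
Product: 31 (2R,3R)-5-bromo-3-(3,5-dihydroxyphenyl)-2-(4-hydroxyphenyl)-2,3-dihydrobenzofuran-7-ol
Conditions: BBr3, CH2Cl2, −78 °C to rt; H2O
Reagents that add atoms: none
Why: Lewis-acid cleavage of the four aryl methyl ethers is done at the fragment stage, where no stilbene is present to undergo acid-triggered cyclisation and the ring is already in its thermodynamic trans form.

Step 20
Reactants: 31 (2R,3R)-5-bromo-3-(3,5-dihydroxyphenyl)-2-(4-hydroxyphenyl)-2,3-dihydrobenzofuran-7-ol
Product: 32 (2R,3R)-5-bromo-3-[3,5-bis(triisopropylsilyloxy)phenyl]-7-(triisopropylsilyloxy)-2-[4-(triisopropylsilyloxy)phenyl]-2,3-dihydrobenzofuran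
Conditions: TIPSOTf, 2,6-lutidine, CH2Cl2, 0 °C to rt
Reagents that add atoms: triisopropylsilyl trifluoromethanesulfonate, CC(C)[Si](OS(=O)(=O)C(F)(F)F)(C(C)C)C(C)C
Why: Exhaustive O-silylation gives ethers that tolerate aryllithium formation and can be removed at the end by fluoride instead of acid.

Step 21
Reactants: 19 1,3-dioxoisoindolin-2-yl (2S,3S)-2-[4-(methanesulfonyloxy)phenyl]-6-(triisopropylsilyloxy)-4-[(E)-4-(triisopropylsilyloxy)styryl]-2,3-dihydrobenzofuran-3-carboxylate; 32 (2R,3R)-5-bromo-3-[3,5-bis(triisopropylsilyloxy)phenyl]-7-(triisopropylsilyloxy)-2-[4-(triisopropylsilyloxy)phenyl]-2,3-dihydrobenzofuran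
Product: 35 (2S,3S)-3-{(2R,3R)-3-[3,5-bis(triisopropylsilyloxy)phenyl]-7-(triisopropylsilyloxy)-2-[4-(triisopropylsilyloxy)phenyl]-2,3-dihydrobenzofuran-5-yl}-2-[4-(methanesulfonyloxy)phenyl]-6-(triisopropylsilyloxy)-4-[(E)-4-(triisopropylsilyloxy)styryl]-2,3-dihydrobenzofuran, via aryllithium 33 (not isolated), via arylzinc chloride 34 (not isolated)
Conditions: 32, t-BuLi (2 equiv), THF, −78 °C; ZnCl2, −78 °C to rt; then 19, NiCl2·glyme (20 mol%), 4,4'-di-tert-butyl-2,2'-bipyridine (40 mol%), THF/DMF, rt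
Reagents that add atoms: none
Why: Nickel-catalysed decarboxylative arylation of a secondary redox-active ester with an arylzinc reagent, in which single-electron reduction and loss of CO2 give a planar benzylic C3 radical that the aryl-nickel species should capture and couple on the face anti to the C2 aryl group, setting C3 as (S) in the trans ring while the primed centres are untouched.

Step 22
Reactants: 35 the hexasilylated monomesylate from step 21
Product: 36 (2S,3S)-3-{(2R,3R)-3-[3,5-bis(triisopropylsilyloxy)phenyl]-7-(triisopropylsilyloxy)-2-[4-(triisopropylsilyloxy)phenyl]-2,3-dihydrobenzofuran-5-yl}-2-(4-hydroxyphenyl)-6-(triisopropylsilyloxy)-4-[(E)-4-(triisopropylsilyloxy)styryl]-2,3-dihydrobenzofuran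
Conditions: LiN(i-Pr)2 (excess), THF, −78 to 0 °C; NH4Cl (aq)
Reagents that add atoms: none
Why: Known cleavage of aryl mesylates by deprotonation of the sulfonyl methyl group and expulsion of the phenoxide with loss of sulfene (E1cB), which should be kinetically much faster at low temperature than deprotonation of the hindered diarylmethine positions and leaves the silyl ethers intact.

Step 23
Reactants: 36 the hexasilyl ether from step 22
Product: 37 (2S,3S)-3-[(2R,3R)-3-(3,5-dihydroxyphenyl)-7-hydroxy-2-(4-hydroxyphenyl)-2,3-dihydrobenzofuran-5-yl]-2-(4-hydroxyphenyl)-4-[(E)-4-hydroxystyryl]-2,3-dihydrobenzofuran-6-ol (CNP0172909.1)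
Conditions: n-Bu4NF, AcOH, THF, 0 °C to rt, argon
Reagents that add atoms: none
Why: Acetic acid-buffered fluoride desilylation should free all six silylated phenols without strong acid, which could cyclise the stilbene onto a neighbouring arene, and without free phenoxide, which could open the 2-(4-hydroxyphenyl) rings through quinone methides.

**Compound list**

1 | 2',4',6'-trihydroxyacetophenone | CC(=O)c1c(O)cc(O)cc1O | starting material
2 | 2',6'-dihydroxy-4'-(triisopropylsilyloxy)acetophenone | CC(=O)c1c(O)cc(O[Si](C(C)C)(C(C)C)C(C)C)cc1O | intermediate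
3 | 2'-benzyloxy-6'-hydroxy-4'-(triisopropylsilyloxy)acetophenone | CC(=O)c1c(O)cc(O[Si](C(C)C)(C(C)C)C(C)C)cc1OCc1ccccc1 | intermediate
4 | (E)-1-[2-benzyloxy-6-hydroxy-4-(triisopropylsilyloxy)phenyl]-3-(dimethylamino)prop-2-en-1-one | CN(C)/C=C/C(=O)c1c(O)cc(O[Si](C(C)C)(C(C)C)C(C)C)cc1OCc1ccccc1 | intermediate (not isolated)
5 | 5-benzyloxy-7-(triisopropylsilyloxy)chromen-4-one | O=c1ccoc2cc(O[Si](C(C)C)(C(C)C)C(C)C)cc(OCc3ccccc3)c12 | intermediate
6 | 4-hydroxyphenylboronic acid | OB(O)c1ccc(O)cc1 | starting material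
7 | (2S)-5-O-benzyl-7-O-(triisopropylsilyl)naringenin | O=C1C[C@@H](c2ccc(O)cc2)Oc2cc(O[Si](C(C)C)(C(C)C)C(C)C)cc(OCc3ccccc3)c12 | intermediate
8 | (2S)-5-O-benzyl-4'-O-methanesulfonyl-7-O-(triisopropylsilyl)naringenin | O=C1C[C@@H](c2ccc(OS(C)(=O)=O)cc2)Oc2cc(O[Si](C(C)C)(C(C)C)C(C)C)cc(OCc3ccccc3)c12 | intermediate (key-step precursor)
9 | (2S)-5-benzyloxy-4-methoxy-2-[4-(methanesulfonyloxy)phenyl]-7-(triisopropylsilyloxy)-2H-chromene | COC1=C[C@@H](c2ccc(OS(C)(=O)=O)cc2)Oc2cc(O[Si](C(C)C)(C(C)C)C(C)C)cc(OCc3ccccc3)c12 | intermediate (not isolated)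
10 | (2R)-5-benzyloxy-4,4-dimethoxy-2-[4-(methanesulfonyloxy)phenyl]-7-(triisopropylsilyloxy)chroman-3-yl(phenyl)iodonium acetate, iodine trans to the C2 aryl group | COC1(OC)[C@H]([I+]c2ccccc2)[C@@H](c2ccc(OS(C)(=O)=O)cc2)Oc2cc(O[Si](C(C)C)(C(C)C)C(C)C)cc(OCc3ccccc3)c12.CC(=O)[O-] | intermediate (not isolated)
11 | methyl (2S,3S)-4-benzyloxy-2-[4-(methanesulfonyloxy)phenyl]-6-(triisopropylsilyloxy)-2,3-dihydrobenzofuran-3-carboxylate | c1ccccc1COc1cc(O[Si](C(C)C)(C(C)C)C(C)C)cc2c1[C@H](C(=O)OC)[C@@H](c1ccc(OS(C)(=O)=O)cc1)O2 | intermediate (key-step product)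
12 | methyl (2S,3S)-4-hydroxy-2-[4-(methanesulfonyloxy)phenyl]-6-(triisopropylsilyloxy)-2,3-dihydrobenzofuran-3-carboxylate | Oc1cc(O[Si](C(C)C)(C(C)C)C(C)C)cc2c1[C@H](C(=O)OC)[C@@H](c1ccc(OS(C)(=O)=O)cc1)O2 | intermediate
13 | methyl (2S,3S)-2-[4-(methanesulfonyloxy)phenyl]-4-(trifluoromethanesulfonyloxy)-6-(triisopropylsilyloxy)-2,3-dihydrobenzofuran-3-carboxylate | O=S(=O)(Oc1cc(O[Si](C(C)C)(C(C)C)C(C)C)cc2c1[C@H](C(=O)OC)[C@@H](c1ccc(OS(C)(=O)=O)cc1)O2)C(F)(F)F | intermediate
14 | 4-acetoxystyrene | CC(=O)Oc1ccc(C=C)cc1 | starting material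
15 | 4-vinylphenol | C=Cc1ccc(O)cc1 | intermediate (not isolated)
16 | 4-(triisopropylsilyloxy)styrene | C=Cc1ccc(O[Si](C(C)C)(C(C)C)C(C)C)cc1 | intermediate
17 | methyl (2S,3S)-2-[4-(methanesulfonyloxy)phenyl]-6-(triisopropylsilyloxy)-4-[(E)-4-(triisopropylsilyloxy)styryl]-2,3-dihydrobenzofuran-3-carboxylate | CC(C)[Si](Oc1ccc(/C=C/c2cc(O[Si](C(C)C)(C(C)C)C(C)C)cc3c2[C@H](C(=O)OC)[C@@H](c2ccc(OS(C)(=O)=O)cc2)O3)cc1)(C(C)C)C(C)C | intermediate
18 | (2S,3S)-2-[4-(methanesulfonyloxy)phenyl]-6-(triisopropylsilyloxy)-4-[(E)-4-(triisopropylsilyloxy)styryl]-2,3-dihydrobenzofuran-3-carboxylic acid | CC(C)[Si](Oc1ccc(/C=C/c2cc(O[Si](C(C)C)(C(C)C)C(C)C)cc3c2[C@H](C(=O)O)[C@@H](c2ccc(OS(C)(=O)=O)cc2)O3)cc1)(C(C)C)C(C)C | intermediate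
19 | 1,3-dioxoisoindolin-2-yl ester of acid 18 | CC(C)[Si](Oc1ccc(/C=C/c2cc(O[Si](C(C)C)(C(C)C)C(C)C)cc3c2[C@H](C(=O)ON2C(=O)c4ccccc4C2=O)[C@@H](c2ccc(OS(C)(=O)=O)cc2)O3)cc1)(C(C)C)C(C)C | intermediate
20 | 5-bromo-2-hydroxy-3-methoxybenzaldehyde | O=Cc1cc(Br)cc(OC)c1O | starting material
21 | 4-methoxybenzyl chloride | COc1ccc(CCl)cc1 | starting material
22 | 5-bromo-3-methoxy-2-(4-methoxybenzyloxy)benzaldehyde | O=Cc1cc(Br)cc(OC)c1OCc1ccc(OC)cc1 | intermediate
23 | 1-bromo-3,5-dimethoxybenzene | COc1cc(Br)cc(OC)c1 | starting material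
24 | 3,5-dimethoxyphenylmagnesium bromide | COc1cc([Mg]Br)cc(OC)c1 | intermediate (not isolated)
25 | [5-bromo-3-methoxy-2-(4-methoxybenzyloxy)phenyl](3,5-dimethoxyphenyl)methanol, racemic | OC(c1cc(OC)cc(OC)c1)c1cc(Br)cc(OC)c1OCc1ccc(OC)cc1 | intermediate
26 | [5-bromo-3-methoxy-2-(4-methoxybenzyloxy)phenyl](3,5-dimethoxyphenyl)methanone | O=C(c1cc(OC)cc(OC)c1)c1cc(Br)cc(OC)c1OCc1ccc(OC)cc1 | intermediate
27 | hydrazone of ketone 26 | NN=C(c1cc(OC)cc(OC)c1)c1cc(Br)cc(OC)c1OCc1ccc(OC)cc1 | intermediate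
28 | [5-bromo-3-methoxy-2-(4-methoxybenzyloxy)phenyl](3,5-dimethoxyphenyl)diazomethane | [N-]=[N+]=C(c1cc(OC)cc(OC)c1)c1cc(Br)cc(OC)c1OCc1ccc(OC)cc1 | intermediate (not isolated)
29 | (2S,3R)-5-bromo-3-(3,5-dimethoxyphenyl)-7-methoxy-2-(4-methoxyphenyl)-2,3-dihydrobenzofuran (cis) | Brc1cc(OC)c2c(c1)[C@@H](c1cc(OC)cc(OC)c1)[C@@H](c1ccc(OC)cc1)O2 | intermediate
30 | (2R,3R)-5-bromo-3-(3,5-dimethoxyphenyl)-7-methoxy-2-(4-methoxyphenyl)-2,3-dihydrobenzofuran (trans) | Brc1cc(OC)c2c(c1)[C@@H](c1cc(OC)cc(OC)c1)[C@H](c1ccc(OC)cc1)O2 | intermediate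
31 | (2R,3R)-5-bromo-3-(3,5-dihydroxyphenyl)-2-(4-hydroxyphenyl)-2,3-dihydrobenzofuran-7-ol | Brc1cc(O)c2c(c1)[C@@H](c1cc(O)cc(O)c1)[C@H](c1ccc(O)cc1)O2 | intermediate
32 | (2R,3R)-5-bromo-3-[3,5-bis(triisopropylsilyloxy)phenyl]-7-(triisopropylsilyloxy)-2-[4-(triisopropylsilyloxy)phenyl]-2,3-dihydrobenzofuran | Brc1cc(O[Si](C(C)C)(C(C)C)C(C)C)c2c(c1)[C@@H](c1cc(O[Si](C(C)C)(C(C)C)C(C)C)cc(O[Si](C(C)C)(C(C)C)C(C)C)c1)[C@H](c1ccc(O[Si](C(C)C)(C(C)C)C(C)C)cc1)O2 | intermediate
33 | 5-lithio analogue of 32 | [Li]c1cc(O[Si](C(C)C)(C(C)C)C(C)C)c2c(c1)[C@@H](c1cc(O[Si](C(C)C)(C(C)C)C(C)C)cc(O[Si](C(C)C)(C(C)C)C(C)C)c1)[C@H](c1ccc(O[Si](C(C)C)(C(C)C)C(C)C)cc1)O2 | intermediate (not isolated)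
34 | 5-(chlorozincio) analogue of 32 | Cl[Zn]c1cc(O[Si](C(C)C)(C(C)C)C(C)C)c2c(c1)[C@@H](c1cc(O[Si](C(C)C)(C(C)C)C(C)C)cc(O[Si](C(C)C)(C(C)C)C(C)C)c1)[C@H](c1ccc(O[Si](C(C)C)(C(C)C)C(C)C)cc1)O2 | intermediate (not isolated)
35 | hexakis-O-triisopropylsilyl 4-O-mesyl trimer (mesylate on the C2 aryl group), (2S,3S,2'R,3'R) | CC(C)[Si](Oc1ccc(/C=C/c2cc(O[Si](C(C)C)(C(C)C)C(C)C)cc3c2[C@H](c2cc(O[Si](C(C)C)(C(C)C)C(C)C)c4c(c2)[C@@H](c2cc(O[Si](C(C)C)(C(C)C)C(C)C)cc(O[Si](C(C)C)(C(C)C)C(C)C)c2)[C@H](c2ccc(O[Si](C(C)C)(C(C)C)C(C)C)cc2)O4)[C@@H](c2ccc(OS(C)(=O)=O)cc2)O3)cc1)(C(C)C)C(C)C | intermediate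
36 | hexakis-O-triisopropylsilyl trimer with free 4-hydroxyphenyl at C2, (2S,3S,2'R,3'R) | CC(C)[Si](Oc1ccc(/C=C/c2cc(O[Si](C(C)C)(C(C)C)C(C)C)cc3c2[C@H](c2cc(O[Si](C(C)C)(C(C)C)C(C)C)c4c(c2)[C@@H](c2cc(O[Si](C(C)C)(C(C)C)C(C)C)cc(O[Si](C(C)C)(C(C)C)C(C)C)c2)[C@H](c2ccc(O[Si](C(C)C)(C(C)C)C(C)C)cc2)O4)[C@@H](c2ccc(O)cc2)O3)cc1)(C(C)C)C(C)C | intermediate
37 | (2S,3S)-3-[(2R,3R)-3-(3,5-dihydroxyphenyl)-7-hydroxy-2-(4-hydroxyphenyl)-2,3-dihydrobenzofuran-5-yl]-2-(4-hydroxyphenyl)-4-[(E)-4-hydroxystyryl]-2,3-dihydrobenzofuran-6-ol | Oc1ccc(/C=C/c2cc(O)cc3c2[C@H](c2cc(O)c4c(c2)[C@@H](c2cc(O)cc(O)c2)[C@H](c2ccc(O)cc2)O4)[C@@H](c2ccc(O)cc2)O3)cc1 | target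

**Step count**

Total: 23 steps. Longest linear sequence: 14 steps (steps 1–8, 10–12, 21–23, from 1 to 37). The primed fragment takes 8 steps (13–20) and the styrene 1 step (9).

**Steps most likely to fail**

1. Step 6 (oxidative ring contraction). The acidic methanolic medium may cleave the aryl silyl ether. The C2 aryl group may migrate instead of the benzo ring, the iodonium intermediate may eliminate to the flavone, or the oxidant may attack the electron-rich benzo ring. The fallback sets out from 8 and comes back at 11, making the same C3–C3a bond by a Wolff ring contraction. Flavanone 8 is acylated at C3 (LiN(SiMe3)2, CF3CO2CH2CF3, THF, −78 °C) to the 3-trifluoroacetyl flavanone F1. Detrifluoroacetylative diazo transfer (MsN3, Et3N, MeCN, H2O) then gives the (2R)-3-diazoflavanone F2. Irradiation in methanol (or PhCO2Ag, Et3N, MeOH) expels nitrogen, and the benzo ring carbon shifts to C3 to give the ring-contracted ketene, which methanol traps as 11 together with its 2,3-cis epimer F3. A catalytic amount of DBU in toluene should equilibrate the mixture to the thermodynamically favoured trans ester 11.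

2. Step 21 (decarboxylative arylation). Capture of the hindered C3 radical by the bulky aryl-nickel species may be slow, so that the radical is reduced or dimerises, and the precious arylzinc reagent, needed in excess, may be lost to protonation or homocoupling. The fallback sets out from 32 and 19 and comes back at 35, running the union as a reductive cross-electrophile coupling without an organometallic partner. Bromide 32 is converted (t-BuLi, THF, −78 °C; then I2) into the (2R,3R)-5-iodo analogue F4. Ester 19 and F4, in near-equimolar amounts, are then coupled with NiBr2·glyme, 4,4'-di-tert-butyl-2,2'-bipyridine and zinc dust in DMA at rt to give 35.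

3. Step 4 (enantioselective conjugate addition). Insertion into the electron-rich 5,7-dioxygenated chromone may be slow, so that protodeboronation of the boronic acid takes over, and facial selectivity may be poor. The fallback sets out from 3 and comes back at 8, bypassing the chromone. Acetophenone 3 and 4-(methanesulfonyloxy)benzaldehyde F5 (from 4-hydroxybenzaldehyde and MsCl) are condensed with pyrrolidine in ethanol (aldol condensation and oxa-Michael ring closure) to the racemic flavanone F6. Preparative chromatography on a polysaccharide carbamate chiral phase then delivers (2S)-8.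

**Further compounds**

F1 | step 6 | (2S)-5-O-benzyl-4'-O-methanesulfonyl-7-O-(triisopropylsilyl)-3-(trifluoroacetyl)naringenin | O=C1C(C(=O)C(F)(F)F)[C@@H](c2ccc(OS(C)(=O)=O)cc2)Oc2cc(O[Si](C(C)C)(C(C)C)C(C)C)cc(OCc3ccccc3)c12
F2 | step 6 | (2R)-3-diazo-5-O-benzyl-4'-O-methanesulfonyl-7-O-(triisopropylsilyl)naringenin | O=C1C(=[N+]=[N-])[C@@H](c2ccc(OS(C)(=O)=O)cc2)Oc2cc(O[Si](C(C)C)(C(C)C)C(C)C)cc(OCc3ccccc3)c12
F3 | step 6 | methyl (2S,3R)-4-benzyloxy-2-[4-(methanesulfonyloxy)phenyl]-6-(triisopropylsilyloxy)-2,3-dihydrobenzofuran-3-carboxylate (2,3-cis epimer of 11) | c1ccccc1COc1cc(O[Si](C(C)C)(C(C)C)C(C)C)cc2c1[C@@H](C(=O)OC)[C@@H](c1ccc(OS(C)(=O)=O)cc1)O2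
F4 | step 21 | (2R,3R)-5-iodo-3-[3,5-bis(triisopropylsilyloxy)phenyl]-7-(triisopropylsilyloxy)-2-[4-(triisopropylsilyloxy)phenyl]-2,3-dihydrobenzofuran | Ic1cc(O[Si](C(C)C)(C(C)C)C(C)C)c2c(c1)[C@@H](c1cc(O[Si](C(C)C)(C(C)C)C(C)C)cc(O[Si](C(C)C)(C(C)C)C(C)C)c1)[C@H](c1ccc(O[Si](C(C)C)(C(C)C)C(C)C)cc1)O2
F5 | step 4 | 4-(methanesulfonyloxy)benzaldehyde | O=Cc1ccc(OS(C)(=O)=O)cc1
F6 | step 4 | racemic 5-O-benzyl-4'-O-methanesulfonyl-7-O-(triisopropylsilyl)naringenin | O=C1CC(c2ccc(OS(C)(=O)=O)cc2)Oc2cc(O[Si](C(C)C)(C(C)C)C(C)C)cc(OCc3ccccc3)c12
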